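**Strategy.** The cyclohexene ring is grown from a four-membered ring. In the target (benzofuranone numbering) the ring oxygens at C4 and C7a sit 1,3 across C3a, the pattern of a 3-alkoxycyclobutanone; this donor–acceptor cyclobutane comes from [2+2] cycloaddition of the ketene of (S)-citronellic acid with a chiral vinyl ether. In the key step a Lewis acid ionises its C2–C3 bond and a silyl enol ether is inserted, expanding the cyclobutanone by two carbons to the cyclohexenone that already carries the C5 side chain, the C6 CH2O carbon and the C7a oxygen. Alkylation at C3a, lactonisation, carbonyl reduction and methylenation complete the ring system.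

Key step: step 5

Remark: induction by the 1-(naphthalen-2-yl)ethyl ether in step 5 is expected from the C–H-eclipsed E-oxocarbenium model (attack anti to the aryl group); the enantiomer of the alcohol that gives the 5R enone 10 is used in step 2.

Step 1
Reactants: 1 (3S)-3,7-dimethyloct-6-enoic acid [(S)-citronellic acid]
Product: 2 (3S)-3,7-dimethyloct-6-enoyl chloride
Conditions: (COCl)2, DMF (cat.), CH2Cl2, 0 °C to rt
Reagents that add atoms: oxalyl chloride ClC(=O)C(=O)Cl
Why: Acid chloride formation through the Vilsmeier-type chloroiminium species is standard and should leave the trisubstituted alkene and the C3 stereocentre untouched.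

Step 2
Reactants: 3 1-(naphthalen-2-yl)ethan-1-ol (enantiomer chosen for the C5 configuration of 10)
Product: 4 2-[1-(ethenyloxy)ethyl]naphthalene
Conditions: vinyl acetate, [Ir(cod)Cl]2 (cat.), Na2CO3, toluene, 100 °C
Reagents that add atoms: vinyl acetate C=COC(C)=O
Why: Iridium-catalysed transfer vinylation of a secondary alcohol forms the vinyl ether at oxygen only, so the carbinol configuration is retained.

Step 3
Reactants: 2 (3S)-3,7-dimethyloct-6-enoyl chloride, 4 2-[1-(ethenyloxy)ethyl]naphthalene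
Product: 6 2-[(2S)-6-methylhept-5-en-2-yl]-3-[1-(naphthalen-2-yl)ethoxy]cyclobutan-1-one (mixture of ring diastereomers), via alkylketene 5 (not isolated)
Conditions: Et3N, toluene, 80 °C, slow addition of 2 (excess) to 4
Reagents that add atoms: none
Why: Dehydrochlorination gives the monoalkylketene, which should undergo the thermal ketene–enol ether [2+2] cycloaddition with the usual regiochemistry (carbonyl carbon to the CH2 terminus) faster than it adds to its own remote alkene; the two new ring stereocentres need no control because both are erased in step 5.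

Step 4
Reactants: 7 1-[(tert-butyldimethylsilyl)oxy]propan-2-one
Product: 8 tert-butyldimethyl({2-[(trimethylsilyl)oxy]prop-2-en-1-yl}oxy)silane
Conditions: LDA, TMSCl (in situ), THF, −78 °C
Reagents that add atoms: chlorotrimethylsilane C[Si](C)(C)Cl
Why: Kinetic deprotonation of the methyl group and in situ O-silylation (silyl enol ether formation) should give the terminal enol ether, the silyloxy-substituted methylene being the slower site.

Step 5
Reactants: 6 2-[(2S)-6-methylhept-5-en-2-yl]-3-[1-(naphthalen-2-yl)ethoxy]cyclobutan-1-one, 8 tert-butyldimethyl({2-[(trimethylsilyl)oxy]prop-2-en-1-yl}oxy)silane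
Product: 10 (5R)-3-{[(tert-butyldimethylsilyl)oxy]methyl}-2-[(2S)-6-methylhept-5-en-2-yl]-5-[1-(naphthalen-2-yl)ethoxy]cyclohex-2-en-1-one, via silyloxycyclohexanone 9 (not isolated)
Conditions: EtAlCl2 (1.5 equiv), CH2Cl2, −78 to −40 °C; then CSA (cat.), CH2Cl2, 0 °C
Reagents that add atoms: none
Why: EtAlCl2 binds the cyclobutanone carbonyl and the strained donor–acceptor bond C2–C3 ionises to an aluminium enolate/oxocarbenium zwitterion; the CH2 terminus of 8 adds to the oxocarbenium carbon (Mukaiyama-type) and the new silyloxocarbenium ion is trapped by the enolate carbon in an intramolecular aldol, a 6-(enolendo)-exo-trig closure that gives 9, from which catalytic acid expels Me3SiOH to give the tetrasubstituted enone. The closest known reaction type is the Lewis acid-promoted formal [4+2] cycloaddition of 3-alkoxycyclobutanones with silyl enol ethers (ring expansion of a donor–acceptor cyclobutane by two carbons). The only stereocentre that survives, C5, is set in the intermolecular addition: the E-oxocarbenium ion should be attacked anti to the naphthyl group of the 1-arylethyl ether in its C–H-eclipsed conformer, with the enantiomer of 3 chosen so that this leads to 5R. The step needs cleavage of C2–C3 rather than C4–C3, which the branched C2 substituent should secure (more substituted enolate, greater strain relief), and it must stop before a second β-elimination of the C5 ether, which low temperature and only catalytic mild acid should secure.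

Step 6
Reactants: 10 (5R)-3-{[(tert-butyldimethylsilyl)oxy]methyl}-2-[(2S)-6-methylhept-5-en-2-yl]-5-[1-(naphthalen-2-yl)ethoxy]cyclohex-2-en-1-one
Product: 11 methyl 2-[(1S,6R)-4-{[(tert-butyldimethylsilyl)oxy]methyl}-3-[(2S)-6-methylhept-5-en-2-yl]-6-[1-(naphthalen-2-yl)ethoxy]-2-oxocyclohex-3-en-1-yl]acetate
Conditions: LDA, THF, −78 °C; BrCH2CO2Me, DMPU, −78 to −40 °C
Reagents that add atoms: methyl bromoacetate COC(=O)CBr
Why: Kinetic α′-deprotonation gives the cross-conjugated lithium dienolate, whose C-alkylation by the α-bromo ester (enolate alkylation) should occur anti to the adjacent ether and so set the new centre trans to it.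

Step 7
Reactants: 11 methyl 2-[(1S,6R)-4-{[(tert-butyldimethylsilyl)oxy]methyl}-3-[(2S)-6-methylhept-5-en-2-yl]-6-[1-(naphthalen-2-yl)ethoxy]-2-oxocyclohex-3-en-1-yl]acetate
Product: 13 (3aS,7aR)-6-(hydroxymethyl)-5-[(2S)-6-methylhept-5-en-2-yl]-3,3a,7,7a-tetrahydro-1-benzofuran-2,4-dione, via hydroxy ester 12 (not isolated)
Conditions: DDQ, CH2Cl2/pH 7 buffer, 0 °C to rt; then CSA, MeOH/CH2Cl2, rt
Reagents that add atoms: none
Why: DDQ oxidation should cleave the secondary naphthylmethyl-type ether by benzylic hydride abstraction without touching the carbinol C–O bond, and acid in methanol then removes the primary silyl ether and closes the trans-fused γ-lactone by transesterification, so the carbinol centre is carried into C7a with retention.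

Step 8
Reactants: 13 (3aS,7aR)-6-(hydroxymethyl)-5-[(2S)-6-methylhept-5-en-2-yl]-3,3a,7,7a-tetrahydro-1-benzofuran-2,4-dione
Product: 14 (3aR,4S,7aR)-4-hydroxy-6-(hydroxymethyl)-5-[(2S)-6-methylhept-5-en-2-yl]-3a,4,7,7a-tetrahydro-1-benzofuran-2(3H)-one
Conditions: Me-CBS (the enantiomer that delivers 14), catecholborane, toluene, −78 °C
Reagents that add atoms: none
Why: Corey–Bakshi–Shibata reduction: with the substituted alkene carbon as the large group the chosen catalyst enantiomer should deliver hydride to the carbonyl face remote from the lactone CH2 on the neighbouring ring-fusion carbon, giving the 4S alcohol cis to the C3a–C3 bond, while lactone and alkenes are inert to catecholborane at −78 °C.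

Step 9
Reactants: 14 (3aR,4S,7aR)-4-hydroxy-6-(hydroxymethyl)-5-[(2S)-6-methylhept-5-en-2-yl]-3a,4,7,7a-tetrahydro-1-benzofuran-2(3H)-one
Product: 15 [(3aR,4S,7aR)-4-hydroxy-5-[(2S)-6-methylhept-5-en-2-yl]-2-oxo-2,3,3a,4,7,7a-hexahydro-1-benzofuran-6-yl]methyl 2-methylpropanoate
Conditions: iPrCOCl, 2,4,6-collidine, CH2Cl2, −40 °C
Reagents that add atoms: 2-methylpropanoyl chloride CC(C)C(Cl)=O
Why: Acylation with the acid chloride and a hindered pyridine base should discriminate the primary allylic alcohol from the hindered secondary allylic alcohol (selective esterification).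

Step 10
Reactants: 15 [(3aR,4S,7aR)-4-hydroxy-5-[(2S)-6-methylhept-5-en-2-yl]-2-oxo-2,3,3a,4,7,7a-hexahydro-1-benzofuran-6-yl]methyl 2-methylpropanoate
Product: 19 [(3aR,4S,7aR)-4-hydroxy-3-methylidene-5-[(2S)-6-methylhept-5-en-2-yl]-2-oxo-2,3,3a,4,7,7a-hexahydro-1-benzofuran-6-yl]methyl 2-methylpropanoate, via silyl ketene acetal 16 (not isolated), via Mannich base 17 (not isolated), via ammonium iodide 18 (not isolated)
Conditions: TMSOTf, Et3N, CH2Cl2, 0 °C; CH2=NMe2+ I−, rt; MeI; aq. NaHCO3; dilute citric acid work-up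
Reagents that add atoms: N,N-dimethylmethyleneiminium iodide (Eschenmoser's salt) C=[N+](C)C.[I-]
Why: Eschenmoser methylenation: soft enolisation gives the lactone silyl ketene acetal (the hydroxyl is masked in situ as its silyl ether), and Mannich reaction with the iminium salt, quaternisation and base-induced elimination of trimethylamine should give the exocyclic alkene under conditions that spare the isobutyrate.

Step 11
Reactants: 19 [(3aR,4S,7aR)-4-hydroxy-3-methylidene-5-[(2S)-6-methylhept-5-en-2-yl]-2-oxo-2,3,3a,4,7,7a-hexahydro-1-benzofuran-6-yl]methyl 2-methylpropanoate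
Product: 21 [(3aR,4S,7aR)-4-hydroxy-3-methylidene-2-oxo-5-[(2S)-5-oxopentan-2-yl]-2,3,3a,4,7,7a-hexahydro-1-benzofuran-6-yl]methyl 2-methylpropanoate, via vicinal diol 20 (not isolated)
Conditions: OsO4 (cat.), NMO, acetone/H2O, 0 °C; then NaIO4
Reagents that add atoms: N-methylmorpholine N-oxide (oxygen source for catalytic OsO4) C[N+]1([O-])CCOCC1
Why: Lemieux–Johnson-type cleavage: osmium tetroxide should dihydroxylate the electron-rich trisubstituted alkene much faster than the electron-poor methylene lactone or the hindered tetrasubstituted ring alkene, and periodate cleaves the diol to the aldehyde.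

Step 12
Reactants: 21 [(3aR,4S,7aR)-4-hydroxy-3-methylidene-2-oxo-5-[(2S)-5-oxopentan-2-yl]-2,3,3a,4,7,7a-hexahydro-1-benzofuran-6-yl]methyl 2-methylpropanoate
Product: 22 [(3aR,4S,7aR)-4-hydroxy-5-[(2S)-5-hydroxypentan-2-yl]-3-methylidene-2-oxo-2,3,3a,4,7,7a-hexahydro-1-benzofuran-6-yl]methyl 2-methylpropanoate
Conditions: NaBH(OAc)3, benzene, 50 °C
Reagents that add atoms: none
Why: Sodium triacetoxyborohydride is a mild hydride donor that reduces aldehydes but should leave the lactone, the ester and the conjugated exocyclic alkene untouched (chemoselective carbonyl reduction).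

Step 13
Reactants: 22 [(3aR,4S,7aR)-4-hydroxy-5-[(2S)-5-hydroxypentan-2-yl]-3-methylidene-2-oxo-2,3,3a,4,7,7a-hexahydro-1-benzofuran-6-yl]methyl 2-methylpropanoate
Product: 23 [(3aR,4S,7aR)-5-[(2S)-5-(acetyloxy)pentan-2-yl]-4-hydroxy-3-methylidene-2-oxo-2,3,3a,4,7,7a-hexahydro-1-benzofuran-6-yl]methyl 2-methylpropanoate
Conditions: Ac2O, pyridine, CH2Cl2, 0 °C
Reagents that add atoms: acetic anhydride CC(=O)OC(C)=O
Why: Acetylation of the unhindered primary alcohol should be much faster than that of the secondary allylic alcohol flanked by the tetrasubstituted alkene and the ring fusion (selective esterification).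

**Compound list**

1 | (3S)-3,7-dimethyloct-6-enoic acid, (S)-citronellic acid | OC(=O)C[C@@H](C)CCC=C(C)C | starting material
2 | (3S)-3,7-dimethyloct-6-enoyl chloride | ClC(=O)C[C@@H](C)CCC=C(C)C | intermediate
3 | 1-(naphthalen-2-yl)ethan-1-ol (one enantiomer; auxiliary stereocentre left unspecified in the SMILES of 3 and its ethers) | OC(C)c1ccc2ccccc2c1 | starting material
4 | 2-[1-(ethenyloxy)ethyl]naphthalene | C=COC(C)c1ccc2ccccc2c1 | intermediate
5 | (3S)-3,7-dimethylocta-1,6-dien-1-one (alkylketene) | O=C=C[C@@H](C)CCC=C(C)C | intermediate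
6 | 2-[(2S)-6-methylhept-5-en-2-yl]-3-[1-(naphthalen-2-yl)ethoxy]cyclobutan-1-one, ring centres as a mixture | O=C1CC(OC(C)c2ccc3ccccc3c2)C1[C@@H](C)CCC=C(C)C | intermediate
7 | 1-[(tert-butyldimethylsilyl)oxy]propan-2-one | CC(=O)CO[Si](C)(C)C(C)(C)C | starting material
8 | tert-butyldimethyl({2-[(trimethylsilyl)oxy]prop-2-en-1-yl}oxy)silane | C=C(O[Si](C)(C)C)CO[Si](C)(C)C(C)(C)C | intermediate
9 | (5R)-3-{[(tert-butyldimethylsilyl)oxy]methyl}-2-[(2S)-6-methylhept-5-en-2-yl]-5-[1-(naphthalen-2-yl)ethoxy]-3-[(trimethylsilyl)oxy]cyclohexan-1-one, C2 and C3 as a mixture | O=C1C[C@H](OC(C)c2ccc3ccccc3c2)CC(CO[Si](C)(C)C(C)(C)C)(O[Si](C)(C)C)C1[C@@H](C)CCC=C(C)C | intermediate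
10 | (5R)-3-{[(tert-butyldimethylsilyl)oxy]methyl}-2-[(2S)-6-methylhept-5-en-2-yl]-5-[1-(naphthalen-2-yl)ethoxy]cyclohex-2-en-1-one | O=C1C[C@H](OC(C)c2ccc3ccccc3c2)CC(CO[Si](C)(C)C(C)(C)C)=C1[C@@H](C)CCC=C(C)C | intermediate
11 | methyl 2-[(1S,6R)-4-{[(tert-butyldimethylsilyl)oxy]methyl}-3-[(2S)-6-methylhept-5-en-2-yl]-6-[1-(naphthalen-2-yl)ethoxy]-2-oxocyclohex-3-en-1-yl]acetate (ether and acetate arm trans) | COC(=O)C[C@H]1[C@H](OC(C)c2ccc3ccccc3c2)CC(CO[Si](C)(C)C(C)(C)C)=C([C@@H](C)CCC=C(C)C)C1=O | intermediate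
12 | methyl 2-[(1S,6R)-4-{[(tert-butyldimethylsilyl)oxy]methyl}-6-hydroxy-3-[(2S)-6-methylhept-5-en-2-yl]-2-oxocyclohex-3-en-1-yl]acetate | COC(=O)C[C@H]1[C@H](O)CC(CO[Si](C)(C)C(C)(C)C)=C([C@@H](C)CCC=C(C)C)C1=O | intermediate
13 | (3aS,7aR)-6-(hydroxymethyl)-5-[(2S)-6-methylhept-5-en-2-yl]-3,3a,7,7a-tetrahydro-1-benzofuran-2,4-dione (trans-fused lactone) | C1C(=O)O[C@@H]2CC(CO)=C([C@@H](C)CCC=C(C)C)C(=O)[C@@H]12 | intermediate
14 | (3aR,4S,7aR)-4-hydroxy-6-(hydroxymethyl)-5-[(2S)-6-methylhept-5-en-2-yl]-3a,4,7,7a-tetrahydro-1-benzofuran-2(3H)-one | C1C(=O)O[C@@H]2CC(CO)=C([C@@H](C)CCC=C(C)C)[C@@H](O)[C@@H]12 | intermediate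
15 | [(3aR,4S,7aR)-4-hydroxy-5-[(2S)-6-methylhept-5-en-2-yl]-2-oxo-2,3,3a,4,7,7a-hexahydro-1-benzofuran-6-yl]methyl 2-methylpropanoate | C1C(=O)O[C@@H]2CC(COC(=O)C(C)C)=C([C@@H](C)CCC=C(C)C)[C@@H](O)[C@@H]12 | intermediate
16 | bis-silyl derivative of 15: trimethylsilyl ketene acetal of the lactone and trimethylsilyl ether at the C4 oxygen, ring configuration as in 15 | C1=C(O[Si](C)(C)C)O[C@@H]2CC(COC(=O)C(C)C)=C([C@@H](C)CCC=C(C)C)[C@@H](O[Si](C)(C)C)[C@@H]12 | intermediate
17 | 3-[(dimethylamino)methyl] derivative of 15 with the C4 oxygen as trimethylsilyl ether (Mannich base, C3 as a mixture) | CN(C)CC1C(=O)O[C@@H]2CC(COC(=O)C(C)C)=C([C@@H](C)CCC=C(C)C)[C@@H](O[Si](C)(C)C)[C@@H]12 | intermediate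
18 | trimethylammonium iodide obtained by N-methylation of 17 | C[N+](C)(C)CC1C(=O)O[C@@H]2CC(COC(=O)C(C)C)=C([C@@H](C)CCC=C(C)C)[C@@H](O[Si](C)(C)C)[C@@H]12.[I-] | intermediate
19 | [(3aR,4S,7aR)-4-hydroxy-3-methylidene-5-[(2S)-6-methylhept-5-en-2-yl]-2-oxo-2,3,3a,4,7,7a-hexahydro-1-benzofuran-6-yl]methyl 2-methylpropanoate | C=C1C(=O)O[C@@H]2CC(COC(=O)C(C)C)=C([C@@H](C)CCC=C(C)C)[C@@H](O)[C@@H]12 | intermediate
20 | side-chain 5,6-diol of 19: [(3aR,4S,7aR)-5-[(2S)-5,6-dihydroxy-6-methylheptan-2-yl]-4-hydroxy-3-methylidene-2-oxo-2,3,3a,4,7,7a-hexahydro-1-benzofuran-6-yl]methyl 2-methylpropanoate, new carbinol centre as a mixture | C=C1C(=O)O[C@@H]2CC(COC(=O)C(C)C)=C([C@@H](C)CCC(O)C(C)(C)O)[C@@H](O)[C@@H]12 | intermediate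
21 | [(3aR,4S,7aR)-4-hydroxy-3-methylidene-2-oxo-5-[(2S)-5-oxopentan-2-yl]-2,3,3a,4,7,7a-hexahydro-1-benzofuran-6-yl]methyl 2-methylpropanoate | C=C1C(=O)O[C@@H]2CC(COC(=O)C(C)C)=C([C@@H](C)CCC=O)[C@@H](O)[C@@H]12 | intermediate
22 | [(3aR,4S,7aR)-4-hydroxy-5-[(2S)-5-hydroxypentan-2-yl]-3-methylidene-2-oxo-2,3,3a,4,7,7a-hexahydro-1-benzofuran-6-yl]methyl 2-methylpropanoate | C=C1C(=O)O[C@@H]2CC(COC(=O)C(C)C)=C([C@@H](C)CCCO)[C@@H](O)[C@@H]12 | intermediate
23 | [(3aR,4S,7aR)-5-[(2S)-5-(acetyloxy)pentan-2-yl]-4-hydroxy-3-methylidene-2-oxo-2,3,3a,4,7,7a-hexahydro-1-benzofuran-6-yl]methyl 2-methylpropanoate (CNP0246650.1) | C=C1C(=O)O[C@@H]2CC(COC(=O)C(C)C)=C([C@@H](C)CCCOC(C)=O)[C@@H](O)[C@@H]12 | target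

**Total step count:** 13. **Longest linear sequence:** 11 steps (steps 1, 3, 5–13).

**Steps most likely to fail**

Step 5 (key step). The addition to the oxocarbenium ion may show poor facial selectivity, and loss of silanol may be followed by β-elimination of the C5 ether and aromatisation. The fallback drops the auxiliary. It sets out from 2: cycloaddition with tert-butyldimethyl(vinyloxy)silane and Et3N gives silyloxycyclobutanone F1. The same EtAlCl2-mediated ring expansion with 8 gives enone F2 as both C5 epimers, the silyl ether being a poorer leaving group in the unwanted elimination. Alkylation as in step 6 gives the trans keto ester F3 in both ring series. HF·pyridine and then CSA give 13 together with its ring-enantiomeric diastereomer, lactone F4. The two are separated by chromatography, at the latest after step 8, where the catalyst-controlled reduction turns the two series into cis- and trans-hydroxy lactones. The route is rejoined at 13.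

Step 6. The lithium dienolate may expel the neighbouring ether (followed by aromatisation) or react at oxygen. The fallback sets out from 10: LDA with TMSCl as internal quench gives the 2-silyloxydiene F5. This is alkylated under Lewis acid conditions (ZnBr2, methyl 2-chloro-2-(phenylsulfanyl)acetate, CH2Cl2) to give the α-phenylsulfanyl ester F6, again anti to the ether. Radical desulfurisation (Bu3SnH, AIBN) returns to 11.

Step 8. Hydride may be delivered to the wrong face of the enone carbonyl (axial attack giving the equatorial alcohol). The fallback sets out from 13: Luche reduction (NaBH4, CeCl3) is used deliberately to give the epimeric diol F7. Acylation as in step 9 gives the mono-isobutyrate F8. Mitsunobu inversion with chloroacetic acid (PPh3, DIAD) gives the chloroacetate F9, and selective cleavage with thiourea and NaHCO3 rejoins the route at 15.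

**Further compounds**

F1 | step 5 | 3-[(tert-butyldimethylsilyl)oxy]-2-[(2S)-6-methylhept-5-en-2-yl]cyclobutan-1-one, ring centres as a mixture | O=C1CC(O[Si](C)(C)C(C)(C)C)C1[C@@H](C)CCC=C(C)C
F2 | step 5 | 5-[(tert-butyldimethylsilyl)oxy]-3-{[(tert-butyldimethylsilyl)oxy]methyl}-2-[(2S)-6-methylhept-5-en-2-yl]cyclohex-2-en-1-one, both C5 epimers | O=C1CC(O[Si](C)(C)C(C)(C)C)CC(CO[Si](C)(C)C(C)(C)C)=C1[C@@H](C)CCC=C(C)C
F3 | step 5 | methyl 2-[6-[(tert-butyldimethylsilyl)oxy]-4-{[(tert-butyldimethylsilyl)oxy]methyl}-3-[(2S)-6-methylhept-5-en-2-yl]-2-oxocyclohex-3-en-1-yl]acetate, silyloxy group and acetate arm trans, both ring series | COC(=O)CC1C(O[Si](C)(C)C(C)(C)C)CC(CO[Si](C)(C)C(C)(C)C)=C([C@@H](C)CCC=C(C)C)C1=O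
F4 | step 5 | (3aR,7aS)-6-(hydroxymethyl)-5-[(2S)-6-methylhept-5-en-2-yl]-3,3a,7,7a-tetrahydro-1-benzofuran-2,4-dione | C1C(=O)O[C@H]2CC(CO)=C([C@@H](C)CCC=C(C)C)C(=O)[C@H]12
F5 | step 6 | cross-conjugated trimethylsilyl dienol ether of 10 (2-silyloxy-1,3-diene, ether carbon configuration as in 10) | C[Si](C)(C)OC1=C[C@H](OC(C)c2ccc3ccccc3c2)CC(CO[Si](C)(C)C(C)(C)C)=C1[C@@H](C)CCC=C(C)C
F6 | step 6 | α-phenylsulfanyl derivative of 11 (sulfur on the acetate CH, that centre as a mixture, ring configuration as in 11) | COC(=O)C(Sc1ccccc1)[C@H]1[C@H](OC(C)c2ccc3ccccc3c2)CC(CO[Si](C)(C)C(C)(C)C)=C([C@@H](C)CCC=C(C)C)C1=O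
F7 | step 8 | (3aR,4R,7aR)-4-hydroxy-6-(hydroxymethyl)-5-[(2S)-6-methylhept-5-en-2-yl]-3a,4,7,7a-tetrahydro-1-benzofuran-2(3H)-one (C4 epimer of 14) | C1C(=O)O[C@@H]2CC(CO)=C([C@@H](C)CCC=C(C)C)[C@H](O)[C@@H]12
F8 | step 8 | C4 epimer of 15 (primary 2-methylpropanoate of F7) | C1C(=O)O[C@@H]2CC(COC(=O)C(C)C)=C([C@@H](C)CCC=C(C)C)[C@H](O)[C@@H]12
F9 | step 8 | chloroacetate of 15 at the C4 oxygen (C4 configuration as in 15) | C1C(=O)O[C@@H]2CC(COC(=O)C(C)C)=C([C@@H](C)CCC=C(C)C)[C@@H](OC(=O)CCl)[C@@H]12
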